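**Plan**

- Numbering: in each ring C1 (quaternary; Me and the C9 acyl group), C2–C4 (CH2), C5 (=C7H–C8H2), C6 (CHOH); primes mark the mirror-image half of this meso target.
- Cuts: C5–C6 and C5′–C6′ (ring bonds, Ni/Cr alkenyl bromide–aldehyde addition), then C4–C5 and C4′–C5′ (Negishi coupling), then C1–C2 (Michael addition to acrolein) and C1–C9 (Claisen acylation) in each fragment. C5/C5′ come from CBr4 and C7–C8–C8′–C7′ from succinaldehyde.
- Enabling feature: each C5 carries C4 trans and C6 cis to C8, so a CBr2 carbon on C7 can accept C4 (trans bromide, Pd) and later C6 (cis bromide, Cr) one at a time.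
- Forward: the chain is joined first. The tetrabromide linchpin is alkylated at one end with the (S)-zinc reagent (step 10) and at the other with its antipode (step 11); both cyclohexane rings close together in the last step.
- Stereochemistry: C1/C1′ from two pseudoenantiomeric organocatalytic Michael additions; the meso pairing from using the two antipodes in sequence; both alkene geometries from trans-selective coupling followed by retentive Ni/Cr addition; C6/C6′ by substrate control from C1/C1′ during ring closure.

Key step: step 11

Remark 1: the target is meso (C1 R, C6 S, C1′ S, C6′ R; both exocyclic alkenes Z), so the route aims at this one achiral stereoisomer.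
Remark 2: the catalyst pseudoenantiomer is chosen to deliver (S)-7 in step 2 and (R)-10 in step 5; the two catalysts are each needed, since both antipodes are used in equal amount.
Remark 3: C6 is carried as a tert-butyl ester and C9 as the ketone. With the ester as senior group the fragment that becomes C1 (R) is named (S); the descriptor change in step 12 reflects CIP priorities only.

**Route**

Step 1
Reactants: 1 4-methylpent-3-enoic acid; 2 tert-butyl propanoate
Product: 5 tert-butyl 2,6-dimethyl-3-oxohept-5-enoate, via acyl imidazolide 3 (not isolated), via lithium ester enolate 4 (not isolated)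
Conditions: 1, CDI (1.1 equiv), THF, 23 °C; cannulate into 2 (2.2 equiv)/LDA (2.2 equiv), THF, −78 °C; AcOH quench at −78 °C
Reagents that add atoms: 1,1′-carbonyldiimidazole, O=C(n1ccnc1)n1ccnc1 (imidazolyl group of intermediate 3 only); lithium diisopropylamide, [Li]N(C(C)C)C(C)C (lithium of intermediate 4 only); no reagent atom remains in 5
Why: Crossed Claisen condensation in which imidazolide 3 C-acylates the preformed ester enolate 4 at −78 °C and the β-keto ester stays as its chelated lithium enolate until the acidic quench, which stops double acylation and keeps the β,γ-alkene out of conjugation; C1 is still enolisable here, so no stereochemistry is at stake.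

Step 2
Reactants: 5 tert-butyl 2,6-dimethyl-3-oxohept-5-enoate; 6 acrolein
Product: 7 tert-butyl (2S)-2,6-dimethyl-3-oxo-2-(3-oxopropyl)hept-5-enoate
Conditions: 9-O-benzylcupreidine or 9-O-benzylcupreine (10 mol %; the pseudoenantiomer that gives 2S), CH2Cl2, −25 °C
Reagents that add atoms: none
Why: Bifunctional cinchona-alkaloid-catalysed asymmetric Michael addition of an α-substituted β-keto ester to acrolein, in which the quinuclidine nitrogen ion-pairs with the enol and the 6′-OH hydrogen-bonds the enal so that acrolein reaches one enolate face and the catalyst sets the quaternary centre C1, while the weak amine base leaves the C(=O)CH2CH= methylene alone.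

Step 3
Reactants: 7 tert-butyl (2S)-2,6-dimethyl-3-oxo-2-(3-oxopropyl)hept-5-enoate
Product: 8 tert-butyl (2S)-2-(3-hydroxypropyl)-2,6-dimethyl-3-oxohept-5-enoate
Conditions: NaBH4, EtOH/CH2Cl2 (3:7), −78 °C
Reagents that add atoms: none
Why: Chemoselective sodium borohydride reduction at −78 °C, where the unhindered aldehyde should be reduced well before the neopentyl-type ketone or the ester, and the tert-butyl ester keeps the resulting δ-hydroxy ester from lactonising.

Step 4
Reactants: 8 tert-butyl (2S)-2-(3-hydroxypropyl)-2,6-dimethyl-3-oxohept-5-enoate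
Product: 9 tert-butyl (2S)-2-(3-iodopropyl)-2,6-dimethyl-3-oxohept-5-enoate
Conditions: I2, PPh3, imidazole, CH2Cl2, 0 °C, dark
Reagents that add atoms: iodine, II
Why: Appel-type iodination in which the primary alcohol is displaced via its alkoxyphosphonium ion by iodide (SN2) under near-neutral conditions that leave the deconjugated enone and the tert-butyl ester alone.

Step 5
Reactants: 5 tert-butyl 2,6-dimethyl-3-oxohept-5-enoate; 6 acrolein
Product: 10 tert-butyl (2R)-2,6-dimethyl-3-oxo-2-(3-oxopropyl)hept-5-enoate
Conditions: 9-O-benzylcupreidine or 9-O-benzylcupreine (10 mol %; the pseudoenantiomer that gives 2R), CH2Cl2, −25 °C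
Reagents that add atoms: none
Why: The same cinchona-catalysed asymmetric Michael addition as in step 2, run with the pseudoenantiomeric catalyst, which presents the opposite enolate face to acrolein and so sets C1′ in the antipodal sense.

Step 6
Reactants: 10 tert-butyl (2R)-2,6-dimethyl-3-oxo-2-(3-oxopropyl)hept-5-enoate
Product: 11 tert-butyl (2R)-2-(3-hydroxypropyl)-2,6-dimethyl-3-oxohept-5-enoate
Conditions: NaBH4, EtOH/CH2Cl2 (3:7), −78 °C
Reagents that add atoms: none
Why: Chemoselective borohydride reduction of the aldehyde in the presence of the hindered ketone and the tert-butyl ester, as in step 3.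

Step 7
Reactants: 11 tert-butyl (2R)-2-(3-hydroxypropyl)-2,6-dimethyl-3-oxohept-5-enoate
Product: 12 tert-butyl (2R)-2-(3-iodopropyl)-2,6-dimethyl-3-oxohept-5-enoate
Conditions: I2, PPh3, imidazole, CH2Cl2, 0 °C, dark
Reagents that add atoms: iodine, II
Why: Appel-type iodination of the primary alcohol by SN2 displacement of the alkoxyphosphonium ion, as in step 4.

Step 8
Reactants: 13 2,5-dimethoxytetrahydrofuran
Product: 14 succinaldehyde
Conditions: H2O, 90 °C; distil off MeOH; extract (CH2Cl2), distil, use fresh
Reagents that add atoms: water, O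
Why: Hydrolysis of the cyclic bis-acetal in hot water, driven by removal of methanol, should free both aldehyde groups (C7 and C7′ with C8–C8′ between them).

Step 9
Reactants: 14 succinaldehyde; 15 carbon tetrabromide
Product: 16 1,1,6,6-tetrabromohexa-1,5-diene
Conditions: 15 (4 equiv), PPh3 (8 equiv), CH2Cl2, 0 °C
Reagents that add atoms: none
Why: Ramirez dibromo-olefination (first stage of the Corey–Fuchs sequence), in which the ylide Ph3P=CBr2 formed from CBr4 and PPh3 undergoes Wittig reaction with both aldehydes and adds C5 and C5′ as CBr2 carbons.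

Step 10
Reactants: 9 tert-butyl (2S)-2-(3-iodopropyl)-2,6-dimethyl-3-oxohept-5-enoate; 16 1,1,6,6-tetrabromohexa-1,5-diene
Product: 18 tert-butyl (2S)-2,6-dimethyl-3-oxo-2-[(4Z)-4,9,9-tribromonona-4,8-dien-1-yl]hept-5-enoate, via (S)-alkylzinc iodide 17 (not isolated)
Conditions: 9, activated Zn dust, LiCl, THF, 35 °C; cannulate into 16 (3 equiv), PdCl2(DPEphos) (5 mol %), THF, 0 → 23 °C
Reagents that add atoms: zinc, [Zn] (held in intermediate 17 only; no reagent atom remains in 18)
Why: LiCl-assisted zinc insertion into the primary C–I bond gives the keto-ester-tolerant alkylzinc iodide 17, which undergoes the palladium-catalysed trans-selective Negishi monoalkylation of a 1,1-dibromoalkene at one CBr2 terminus of 16 (oxidative addition at the bromide trans to the chain, retention on reductive elimination, C4–C5 formed), with the threefold excess of 16 holding back alkylation at both ends.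

Step 11
Reactants: 12 tert-butyl (2R)-2-(3-iodopropyl)-2,6-dimethyl-3-oxohept-5-enoate; 18 tert-butyl (2S)-2,6-dimethyl-3-oxo-2-[(4Z)-4,9,9-tribromonona-4,8-dien-1-yl]hept-5-enoate
Product: 20 di-tert-butyl (2S,6Z,10Z,15R)-6,11-dibromo-2,15-dimethyl-2,15-bis(4-methylpent-3-enoyl)hexadeca-6,10-dienedioate, via (R)-alkylzinc iodide 19 (not isolated)
Conditions: 12 (1.3 equiv), activated Zn dust, LiCl, THF, 35 °C; cannulate into 18, PdCl2(DPEphos) (5 mol %), THF, 0 → 23 °C
Reagents that add atoms: zinc, [Zn] (held in intermediate 19 only; no reagent atom remains in 20)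
Why: Pd(0) carrying the wide-bite-angle DPEphos ligand inserts into the C–Br bond of the remaining CBr2 terminus of 18 that lies trans to the C8′ chain (the less hindered one, cis to H), alkylzinc iodide 19 transmetallates, and reductive elimination forms C4′–C5′ with retention, leaving the bromide cis to C8′. The closest known reaction type is the palladium-catalysed trans-selective monoalkylation (Negishi coupling) of 1,1-dihalo-1-alkenes with alkylzinc reagents. No ring closes and no stereocentre is created; the step fixes the second C=C geometry and, because 19 is the antipode of 17, the heterochiral (meso) pairing of C1 and C1′ without any induction across the four-carbon linker. Three selectivities are needed: trans over cis bromide (sterics of the dibromoalkene plus the bidentate ligand), mono- over geminal dialkylation (the product is a more hindered, electron-richer internal alkenyl bromide that adds to Pd(0) more slowly than a CBr2 carbon), and the CBr2 terminus over the resident (Z)-bromide of 18 (same argument). Fast reductive elimination from the wide-bite-angle complex should outrun β-hydride elimination of the primary alkyl group, and the neutral organozinc leaves the ketones, the tert-butyl esters and the deconjugated prenyl alkenes alone.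

Step 12
Reactants: 20 di-tert-butyl (2S,6Z,10Z,15R)-6,11-dibromo-2,15-dimethyl-2,15-bis(4-methylpent-3-enoyl)hexadeca-6,10-dienedioate
Product: 21 (2R,6Z,10Z,15S)-6,11-dibromo-2,15-bis(1-hydroxy-4-methylpent-3-en-1-yl)-2,15-dimethylhexadeca-6,10-diene-1,16-diol (mixture of epimers at the two side-chain carbinols)
Conditions: LiAlH4 (excess), THF, 0 → 23 °C
Reagents that add atoms: none
Why: Lithium aluminium hydride reduction of both ketones and both hindered tert-butyl esters to the bis(1,3-diol), unactivated alkenyl bromides and isolated alkenes being inert to this reagent at or below room temperature; the C9/C9′ carbinol centres form as mixtures and are erased in step 13.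

Step 13
Reactants: 21 (2R,6Z,10Z,15S)-6,11-dibromo-2,15-bis(1-hydroxy-4-methylpent-3-en-1-yl)-2,15-dimethylhexadeca-6,10-diene-1,16-diol
Product: 22 (2R,6Z,10Z,15S)-6,11-dibromo-2,15-dimethyl-2,15-bis(4-methylpent-3-enoyl)hexadeca-6,10-dienedial
Conditions: Dess–Martin periodinane (excess), NaHCO3 (buffer), CH2Cl2, 0 → 23 °C; used directly
Reagents that add atoms: none
Why: Dess–Martin oxidation under bicarbonate buffer turns the primary alcohols into the C6/C6′ aldehydes and the secondary alcohols back into the C9/C9′ ketones without base, so the non-enolisable β-keto aldehydes should not be deformylated and the β,γ-alkenes should not move into conjugation.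

Step 14
Reactants: 22 (2R,6Z,10Z,15S)-6,11-dibromo-2,15-dimethyl-2,15-bis(4-methylpent-3-enoyl)hexadeca-6,10-dienedial
Product: 23 1-[(1R,2S,3Z)-2-hydroxy-3-{4-[(1Z,2R,3S)-2-hydroxy-3-methyl-3-(4-methylpent-3-enoyl)cyclohexylidene]butylidene}-1-methylcyclohexyl]-4-methylpent-3-en-1-one (target)
Conditions: CrCl2 (10 equiv), NiCl2 (0.1 equiv), degassed DMSO, 23 °C, 0.005 M
Reagents that add atoms: none
Why: Twofold intramolecular Nozaki–Hiyama–Kishi reaction in which Ni(0) inserts into each (Z)-alkenyl bromide, transmetallation gives an alkenylchromium(III) species that adds to the aldehyde (not to the equally distant C9 ketone) to close each six-membered ring at C5–C6 with retention of alkene geometry (C6 cis to C8), and C6 is set under control of the adjacent quaternary C1, the expected transition state having the C6–O bond pseudoaxial (no A(1,3) strain with C8) and gauche to the equatorial C9 acyl group whose oxygen can share chromium, which puts OH cis to acyl and trans to methyl in each ring.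

**Compound list**

1 | 4-methylpent-3-enoic acid | CC(C)=CCC(=O)O | starting material
2 | tert-butyl propanoate | CCC(=O)OC(C)(C)C | starting material
3 | 1-(4-methylpent-3-enoyl)-1H-imidazole (acyl imidazolide) | CC(C)=CCC(=O)n1ccnc1 | intermediate
4 | lithium enolate of tert-butyl propanoate | CC=C(O[Li])OC(C)(C)C | intermediate
5 | tert-butyl 2,6-dimethyl-3-oxohept-5-enoate (racemic at the enolisable C2) | CC(C)=CCC(=O)C(C)C(=O)OC(C)(C)C | intermediate
6 | acrolein | C=CC=O | starting material
7 | tert-butyl (2S)-2,6-dimethyl-3-oxo-2-(3-oxopropyl)hept-5-enoate | CC(C)=CCC(=O)[C@@](C)(C(=O)OC(C)(C)C)CCC=O | intermediate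
8 | tert-butyl (2S)-2-(3-hydroxypropyl)-2,6-dimethyl-3-oxohept-5-enoate | CC(C)=CCC(=O)[C@@](C)(C(=O)OC(C)(C)C)CCCO | intermediate
9 | tert-butyl (2S)-2-(3-iodopropyl)-2,6-dimethyl-3-oxohept-5-enoate | CC(C)=CCC(=O)[C@@](C)(C(=O)OC(C)(C)C)CCCI | intermediate
10 | tert-butyl (2R)-2,6-dimethyl-3-oxo-2-(3-oxopropyl)hept-5-enoate | CC(C)=CCC(=O)[C@](C)(C(=O)OC(C)(C)C)CCC=O | intermediate
11 | tert-butyl (2R)-2-(3-hydroxypropyl)-2,6-dimethyl-3-oxohept-5-enoate | CC(C)=CCC(=O)[C@](C)(C(=O)OC(C)(C)C)CCCO | intermediate
12 | tert-butyl (2R)-2-(3-iodopropyl)-2,6-dimethyl-3-oxohept-5-enoate | CC(C)=CCC(=O)[C@](C)(C(=O)OC(C)(C)C)CCCI | intermediate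
13 | 2,5-dimethoxytetrahydrofuran | COC1CCC(OC)O1 | starting material
14 | succinaldehyde (butanedial) | O=CCCC=O | intermediate
15 | carbon tetrabromide | BrC(Br)(Br)Br | starting material
16 | 1,1,6,6-tetrabromohexa-1,5-diene | BrC(Br)=CCCC=C(Br)Br | intermediate
17 | [(4S)-4-(tert-butoxycarbonyl)-4,8-dimethyl-5-oxonon-7-en-1-yl]zinc iodide | CC(C)=CCC(=O)[C@@](C)(C(=O)OC(C)(C)C)CCC[Zn]I | intermediate
18 | tert-butyl (2S)-2,6-dimethyl-3-oxo-2-[(4Z)-4,9,9-tribromonona-4,8-dien-1-yl]hept-5-enoate | CC(C)=CCC(=O)[C@@](C)(C(=O)OC(C)(C)C)CCC/C(Br)=C/CCC=C(Br)Br | intermediate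
19 | [(4R)-4-(tert-butoxycarbonyl)-4,8-dimethyl-5-oxonon-7-en-1-yl]zinc iodide | CC(C)=CCC(=O)[C@](C)(C(=O)OC(C)(C)C)CCC[Zn]I | intermediate
20 | di-tert-butyl (2S,6Z,10Z,15R)-6,11-dibromo-2,15-dimethyl-2,15-bis(4-methylpent-3-enoyl)hexadeca-6,10-dienedioate (meso) | CC(C)=CCC(=O)[C@@](C)(C(=O)OC(C)(C)C)CCC/C(Br)=C/CC/C=C(Br)/CCC[C@@](C)(C(=O)OC(C)(C)C)C(=O)CC=C(C)C | intermediate
21 | (2R,6Z,10Z,15S)-6,11-dibromo-2,15-bis(1-hydroxy-4-methylpent-3-en-1-yl)-2,15-dimethylhexadeca-6,10-diene-1,16-diol (side-chain carbinol epimers) | CC(C)=CCC(O)[C@@](C)(CO)CCC/C(Br)=C/CC/C=C(Br)/CCC[C@@](C)(CO)C(O)CC=C(C)C | intermediate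
22 | (2R,6Z,10Z,15S)-6,11-dibromo-2,15-dimethyl-2,15-bis(4-methylpent-3-enoyl)hexadeca-6,10-dienedial (meso) | CC(C)=CCC(=O)[C@@](C)(C=O)CCC/C(Br)=C/CC/C=C(Br)/CCC[C@@](C)(C=O)C(=O)CC=C(C)C | intermediate
23 | 1-[(1R,2S,3Z)-2-hydroxy-3-{4-[(1Z,2R,3S)-2-hydroxy-3-methyl-3-(4-methylpent-3-enoyl)cyclohexylidene]butylidene}-1-methylcyclohexyl]-4-methylpent-3-en-1-one (CNP0297042.2, meso) | CC(C)=CCC(=O)[C@]1(C)CCC/C(=C/CC/C=C2/CCC[C@](C)(C(=O)CC=C(C)C)[C@@H]2O)[C@@H]1O | target

**Totals**

Total step count: 14.
Longest linear sequence: 9 steps (1, 2, 3, 4, 10, 11, 12, 13, 14) from 4-methylpent-3-enoic acid.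

**Steps most likely to fail**

Step 14. The alkenylchromium may add to the aldehyde with poor facial selectivity in one or both rings, because C6 and C6′ rest on substrate control from C1 and C1′ alone. The fallback sets out from 22 and comes back at 23. The Ni/Cr closure is run without regard to the carbinol configuration to give the C6/C6′-epimeric ring-closed diols F1. Manganese dioxide in CH2Cl2 then oxidises these allylic alcohols to the cross-conjugated bis(enone) F2. A Luche reduction (NaBH4, CeCl3·7H2O, MeOH, −78 °C) should reduce each ring enone ahead of the isolated neopentyl C9 ketone. Hydride is delivered axially, so the face is decided by ring conformation (an axial acyl group, which keeps the two carbonyl dipoles apart, would give OH cis to acyl) and need not follow the Ni/Cr result. C6 is thus set by C–H instead of C–C bond formation.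

Step 10. The alkylzinc may react at both ends of the linchpin, or twice at one carbon, before the excess of 16 intervenes, and the mono-adduct must be freed from much unreacted tetrabromide. The same coupling recurs in step 11, but there only one CBr2 terminus is left. The fallback sets out from 9 (as its zinc reagent 17) and comes back at 18. Commercial 4-[(tert-butyldimethylsilyl)oxy]butanal F3 is converted with CBr4/PPh3 into tert-butyl[(5,5-dibromopent-4-en-1-yl)oxy]dimethylsilane F4, a linchpin with a single CBr2 terminus that can be used 1:1. The same trans-selective Negishi coupling with 17 should give the (Z)-bromoalkene silyl ether F5. HF·pyridine frees the primary alcohol F6, and buffered Dess–Martin oxidation gives the aldehyde F7. A second CBr4/PPh3 olefination, in which the aldehyde reacts and the hindered ketone does not, adds C5′ as CBr2 and arrives at 18 for step 11.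

Step 2 (and its mirror, step 5). Enantiofacial discrimination on this acyclic keto ester may be incomplete, and an enantiomerically impure fragment would carry through as the C1/C1′-homochiral diastereomer of 20. The fallback sets out from 5 and comes back at 8 and 11. Triethylamine-catalysed Michael addition of 5 to acrolein gives the racemic aldehyde F8, and borohydride reduction as in step 3 gives the racemic alcohol F9. Preparative chromatography of F9 on a chiral stationary phase (SFC) separates it into 8 and 11. Because the meso target consumes both antipodes in equal amount, neither is discarded.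

**Further compounds**

F1 | step 14 | C6/C6′-epimeric mixture of the ring-closed diol | CC(C)=CCC(=O)[C@]1(C)CCC/C(=C/CC/C=C2/CCC[C@](C)(C(=O)CC=C(C)C)C2O)C1O
F2 | step 14 | bis(enone) with C6 and C6′ as ring ketones | CC(C)=CCC(=O)[C@]1(C)CCC/C(=C/CC/C=C2/CCC[C@](C)(C(=O)CC=C(C)C)C2=O)C1=O
F3 | step 10 | 4-[(tert-butyldimethylsilyl)oxy]butanal | O=CCCCO[Si](C)(C)C(C)(C)C
F4 | step 10 | tert-butyl[(5,5-dibromopent-4-en-1-yl)oxy]dimethylsilane | BrC(Br)=CCCCO[Si](C)(C)C(C)(C)C
F5 | step 10 | tert-butyl (2S)-2-[(4Z)-4-bromo-8-{[tert-butyl(dimethyl)silyl]oxy}oct-4-en-1-yl]-2,6-dimethyl-3-oxohept-5-enoate | CC(C)=CCC(=O)[C@@](C)(C(=O)OC(C)(C)C)CCC/C(Br)=C/CCCO[Si](C)(C)C(C)(C)C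
F6 | step 10 | tert-butyl (2S)-2-[(4Z)-4-bromo-8-hydroxyoct-4-en-1-yl]-2,6-dimethyl-3-oxohept-5-enoate | CC(C)=CCC(=O)[C@@](C)(C(=O)OC(C)(C)C)CCC/C(Br)=C/CCCO
F7 | step 10 | tert-butyl (2S)-2-[(4Z)-4-bromo-8-oxooct-4-en-1-yl]-2,6-dimethyl-3-oxohept-5-enoate | CC(C)=CCC(=O)[C@@](C)(C(=O)OC(C)(C)C)CCC/C(Br)=C/CCC=O
F8 | step 2 | tert-butyl 2,6-dimethyl-3-oxo-2-(3-oxopropyl)hept-5-enoate (racemic) | CC(C)=CCC(=O)C(C)(C(=O)OC(C)(C)C)CCC=O
F9 | step 2 | tert-butyl 2-(3-hydroxypropyl)-2,6-dimethyl-3-oxohept-5-enoate (racemic) | CC(C)=CCC(=O)C(C)(C(=O)OC(C)(C)C)CCCO
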